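If isomer of the product A creeps towards an end like a first-order lag, its rate falls in step with the distance left, so two slopes of the dusk run give both that end and the time constant (relaxation time).

the same everywhere: catalyst 0.2 mol%; added ligand 1.1 mM

| run | substrate | remark | time |
|---|---|---|---|
| dusk | 0.10 M | run made earlier |  |
| flask | 0.20 M |  | 15 d |

- dusk (time / h: isomer of the product A / %, target / %, substrate / %): 3.00: 2.4, 9.6, 19.9; 10.0: 7.9, 13.9, 18.1; 15.0: 11.7, 14.0, 17.0; 25.0: 15.4, 14.8, 15.8; 40.0: 21.8, 14.4, 15.2

(readings scatter by 0.5 percentage points)

- no earlier run changes the charge of catalyst; that part of a forecast is a guess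

1. share of isomer of the product A in isomer of the product A plus target at 30 min
2. share of isomer of the product A in isomer of the product A plus target at 15 d
3. which of isomer of the product A and target there is more of at 15 d

Between 25.0 h and 40.0 h of the dusk run, the target goes from 14.8 % to 14.4 % and the substrate from 15.8 % to 15.2 %, moves of about the scatter, yet isomer of the product A climbs from 15.4 % to 21.8 %. The gain is matched outside the readings: from 3.00 h to 40.0 h of the dusk run it gains 19 percentage points, while the part of the charge that is unread loses 20 points.

The early slope is 0.00790 h⁻¹ of the charge at a mean amount of 3.95 %; the late slope is 0.00427 h⁻¹ at 18.6 %. So: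

rate constant = (early slope − late slope) / (difference of amounts) = 0.0248 h⁻¹, time constant = 40.3 h

end amount of isomer of the product A = 35.8 %

Late in the dusk run, the readings put the target at 17.9 % of whatever is not isomer of the product A; kept at that fraction, it comes to 11.5 % at the end.

The end share, [isomer of the product A] / ([isomer of the product A] + [target]) once nothing moves, is then 75.7 %. This reckoning assumes that the share carries over to the flask, where 15 d spans 8.93 of the dusk run's time constants.

The forecast gives 14 % at 30 min and 85 % at 15 d, the latter higher than this end share, with isomer of the product A ahead, calling isomer of the product A “a slow, nearly irreversible sink”.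

The flask gives 7.65 % at 30 min and 73.7 % at 15 d, with isomer of the product A ahead, 32.8 % against 11.7 %. At 150 d the flask still holds 32.8 % of isomer of the product A and 11.7 % of target.

    substrate ⇌ target (K = 0.920, k = 2.90 × 10⁻⁵ s⁻¹)
    isomer of the product A ⇌ isomer of the product B (K = 1.30, k = 4.90 × 10⁻⁶ s⁻¹)
    target + catalyst ⇌ isomer of the product A + catalyst, rate k3*[catalyst]*[target] forward; the back reaction follows from the equilibrium constant (K = 2.80, k = 0.00520 M⁻¹ s⁻¹)
    catalyst + added ligand ⇌ idle complex (K = 220 M⁻¹, k = 0.0120 M⁻¹ s⁻¹)
    isomer of the product B + catalyst ⇌ substrate + catalyst, rate k5*[catalyst]*[isomer of the product B] forward; the back reaction follows from the equilibrium constant (k = 0.490 M⁻¹ s⁻¹)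

The end share from the dusk slopes, 75.7 %, lies 2 points above the flask's value. The neighbour charged with 0.34 M of substrate ends at 73.7 %, 2 points below that same end share.

The numbers in the tables are calculated with constants of no real substance; noise was put on by code.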